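## Retrosynthetic overview

- The exocyclic CH2 goes on last, by decarboxylative methylenation of the trans-paraconic diacid (carbon from formaldehyde).
- The γ-lactone is the only ring and closes in the fourth step from a syn γ-hydroxy triester. Both stereocentres come from one dynamic-kinetic asymmetric hydrogenation of a racemic, freely enolising 2-acylsuccinate.
- The key C–C bond (future carbinol carbon to future carboxyl-bearing ring carbon) is a Stetter addition. A carbene-bound acyl anion equivalent of methyl 16-oxohexadecanoate adds to dimethyl fumarate, joining two carbons that are both electrophilic in the reactants.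
- The aldehyde comes from the bulk musk lactone 16-hexadecanolide by methanolysis and oxidation.

Assumption: the SMILES is read as the trans acid (2R,3S)-2-(14-carboxytetradecyl)-4-methylidene-5-oxooxolane-3-carboxylic acid (carbinol carbon R, carboxyl-bearing ring carbon S).

## Route

Step 1
Reactants: 1 16-hexadecanolide (oxacycloheptadecan-2-one)
Product: 2 methyl 16-hydroxyhexadecanoate
Conditions: MeOH, H2SO4 (cat.), reflux
Reagents that add atoms: methanol, CO
Why: Acid-catalysed transesterification (Fischer-type methanolysis) in a large excess of methanol opens the unstrained macrolactone to the hydroxy ester; no stereocentre is involved.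

Step 2
Reactants: 2 methyl 16-hydroxyhexadecanoate
Product: 3 methyl 16-oxohexadecanoate
Conditions: PhI(OAc)2 (1.1 equiv), 2,2,6,6-tetramethylpiperidin-1-oxyl (TEMPO, 10 mol%), CH2Cl2, rt
Reagents that add atoms: none
Why: Oxoammonium-mediated alcohol oxidation (TEMPO/PhI(OAc)2) stops at the aldehyde under anhydrous conditions and leaves the methyl ester untouched; no stereocentre is involved.

Step 3
Reactants: 3 methyl 16-oxohexadecanoate; 4 dimethyl fumarate
Product: 6 dimethyl 2-(16-methoxy-16-oxohexadecanoyl)butanedioate (racemic), via Breslow intermediate 5 (not isolated)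
Conditions: 3-benzyl-5-(2-hydroxyethyl)-4-methylthiazolium chloride (10 mol%), Et3N (0.5 equiv), 4 (1.05 equiv), 1,4-dioxane, 80 °C
Reagents that add atoms: none
Why: Stetter reaction: the thiazol-2-ylidene turns the aldehyde carbon into a nucleophilic acyl anion equivalent (Breslow intermediate 5) that adds irreversibly to the β-carbon of the fumarate, so two carbons that are both electrophilic in the reactants become bonded, and the new α-stereocentre of the β-keto ester is knowingly left racemic and enolisable for the next step.

Step 4
Reactants: 6 dimethyl 2-(16-methoxy-16-oxohexadecanoyl)butanedioate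
Product: 8 (2R,3S)-2-(14-carboxytetradecyl)-5-oxooxolane-3-carboxylic acid, via hydroxy triester 7 (not isolated)
Conditions: H2 (50 bar), [RuCl(p-cymene)((R)-BINAP)]Cl (1 mol%; BINAP = 2,2'-bis(diphenylphosphanyl)-1,1'-binaphthyl), CH2Cl2, 50 °C; then concentrate, 6 M HCl, 1,4-dioxane, reflux
Reagents that add atoms: water, O
Why: Noyori asymmetric hydrogenation with dynamic kinetic resolution: 6 racemises through its enol faster than it is reduced, the (R)-BINAP–Ru hydride (the ligand enantiomer that gives (R)-3-hydroxyalkanoates from 3-oxoalkanoates) reduces the ester-chelated ketone to the (R)-carbinol and should prefer the (2S)-epimer by analogy with 2-(amidomethyl)-3-oxo esters, so both stereocentres arise here as syn hydroxy triester 7, which 6 M HCl then hydrolyses and closes to the trans γ-lactone (also the thermodynamically favoured epimer).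

Step 5
Reactants: 8 (2R,3S)-2-(14-carboxytetradecyl)-5-oxooxolane-3-carboxylic acid
Product: 11 (2R,3S)-2-(14-carboxytetradecyl)-4-methylidene-5-oxooxolane-3-carboxylic acid (CNP0222442.1), via α-carboxy lactone 9 (not isolated), via Mannich base 10 (not isolated)
Conditions: MeOMgOCO2Me (2 M in DMF, excess), 135 °C; then cold aq. HCl, extract; then 37% aq. HCHO, PhNHMe, NaOAc, AcOH, rt
Reagents that add atoms: formaldehyde, C=O
Why: Stiles carboxylation followed by decarboxylative Mannich methylenation: MeOMgOCO2Me carboxylates only the lactone α-CH2 (chelated magnesium enolate–carboxylate) while both carboxylic acids sit as inert magnesium carboxylates, and malonic-type acid 9 then condenses with formaldehyde and N-methylaniline to Mannich base 10, which fragments with loss of CO2 and the amine to the exocyclic alkene without touching either stereocentre.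

## Compound list

1 | 16-hexadecanolide (oxacycloheptadecan-2-one) | O=C1CCCCCCCCCCCCCCCO1 | starting material
2 | methyl 16-hydroxyhexadecanoate | COC(=O)CCCCCCCCCCCCCCCO | intermediate
3 | methyl 16-oxohexadecanoate | COC(=O)CCCCCCCCCCCCCCC=O | intermediate
4 | dimethyl fumarate | COC(=O)/C=C/C(=O)OC | starting material
5 | Breslow intermediate: methyl 16-[3-benzyl-5-(2-hydroxyethyl)-4-methyl-1,3-thiazol-2(3H)-ylidene]-16-hydroxyhexadecanoate | COC(=O)CCCCCCCCCCCCCCC(O)=C1SC(CCO)=C(C)N1Cc2ccccc2 | intermediate
6 | dimethyl 2-(16-methoxy-16-oxohexadecanoyl)butanedioate (racemic) | COC(=O)CC(C(=O)OC)C(=O)CCCCCCCCCCCCCCC(=O)OC | intermediate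
7 | hydroxy triester: dimethyl (2S)-2-[(1R)-1-hydroxy-16-methoxy-16-oxohexadecyl]butanedioate | COC(=O)C[C@H](C(=O)OC)[C@H](O)CCCCCCCCCCCCCCC(=O)OC | intermediate
8 | (2R,3S)-2-(14-carboxytetradecyl)-5-oxooxolane-3-carboxylic acid | C1C(=O)O[C@H](CCCCCCCCCCCCCCC(=O)O)[C@H]1C(=O)O | intermediate
9 | α-carboxy lactone: (2R,3S)-2-(14-carboxytetradecyl)-5-oxooxolane-3,4-dicarboxylic acid (C4 epimers) | OC(=O)C1C(=O)O[C@H](CCCCCCCCCCCCCCC(=O)O)[C@H]1C(=O)O | intermediate
10 | Mannich base: (2R,3S)-2-(14-carboxytetradecyl)-4-[(N-methylanilino)methyl]-5-oxooxolane-3,4-dicarboxylic acid (C4 epimers) | CN(c1ccccc1)CC2(C(=O)O)C(=O)O[C@H](CCCCCCCCCCCCCCC(=O)O)[C@H]2C(=O)O | intermediate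
11 | (2R,3S)-2-(14-carboxytetradecyl)-4-methylidene-5-oxooxolane-3-carboxylic acid (CNP0222442.1) | C=C1C(=O)O[C@H](CCCCCCCCCCCCCCC(=O)O)[C@H]1C(=O)O | target

## Step count and risks

Total step count: 5. Longest linear sequence: 5 (steps 1 to 5; dimethyl fumarate is purchased).

Steps most likely to fail:

**Step 3 (Stetter addition).** The unbranched aldehyde can divert into acyloin or aldol products, and the acidic product 6 can add to excess fumarate. The fallback sets out from 3 and comes back at 6. Tin-catalysed Roskamp homologation of 3 with methyl diazoacetate (SnCl2, CH2Cl2, rt) gives the β-keto ester dimethyl 3-oxooctadecanedioate F1. Its enolate is then C-alkylated with methyl bromoacetate (K2CO3, acetone, reflux), the α-halo ester acting as an electrophilic acetate α-carbon, to give 6.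

**Step 4 (dynamic-kinetic hydrogenation).** The carbinol centre should form with high selectivity, but the syn preference rests on analogy, so the syn:anti ratio may be poor if enolisation is slow or the CH2CO2Me group directs weakly. The fallback sets out from 7 and comes back at 8, replacing kinetic control at the second centre by thermodynamic control. Crude 7 is lactonised (4-methylbenzenesulfonic acid, toluene, 80 °C) to methyl (2R)-2-(15-methoxy-15-oxopentadecyl)-5-oxooxolane-3-carboxylate F2 as a mixture of C3 epimers. This is equilibrated at the ester-bearing carbon with 1,8-diazabicyclo[5.4.0]undec-7-ene (DBU, toluene, 60 °C) to the trans diester methyl (2R,3S)-2-(15-methoxy-15-oxopentadecyl)-5-oxooxolane-3-carboxylate F3; the carbinol centre is not affected. Hydrolysis with 6 M HCl in 1,4-dioxane at reflux then gives 8.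

**Step 5 (carboxylation and methylenation).** The triply acidic substrate may form poorly soluble magnesium salts and carboxylate incompletely, and the product can isomerise to the endocyclic butenolide on prolonged heating. The fallback sets out from 8 and comes back at 11. Acid 8 is converted with LiN(iPr)2 (3.3 equiv, THF, −78 °C) into its dicarboxylate lactone enolate and trapped with [Me2N=CH2]I. This gives the aminomethyl lactone (2R,3S)-2-(14-carboxytetradecyl)-4-[(dimethylamino)methyl]-5-oxooxolane-3-carboxylic acid F4. Quaternisation with MeI in MeOH gives [(4S,5R)-4-carboxy-5-(14-carboxytetradecyl)-2-oxooxolan-3-yl]methyl-trimethylazanium iodide F5. Stirring F5 with aqueous NaHCO3 and ethyl acetate eliminates the ammonium group to give 11.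

## Further compounds

F1 | step 3 | dimethyl 3-oxooctadecanedioate | COC(=O)CC(=O)CCCCCCCCCCCCCCC(=O)OC
F2 | step 4 | methyl (2R)-2-(15-methoxy-15-oxopentadecyl)-5-oxooxolane-3-carboxylate (mixture of C3 epimers) | C1C(=O)O[C@H](CCCCCCCCCCCCCCC(=O)OC)C1C(=O)OC
F3 | step 4 | methyl (2R,3S)-2-(15-methoxy-15-oxopentadecyl)-5-oxooxolane-3-carboxylate | C1C(=O)O[C@H](CCCCCCCCCCCCCCC(=O)OC)[C@H]1C(=O)OC
F4 | step 5 | (2R,3S)-2-(14-carboxytetradecyl)-4-[(dimethylamino)methyl]-5-oxooxolane-3-carboxylic acid (C4 epimers) | CN(C)CC1C(=O)O[C@H](CCCCCCCCCCCCCCC(=O)O)[C@H]1C(=O)O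
F5 | step 5 | [(4S,5R)-4-carboxy-5-(14-carboxytetradecyl)-2-oxooxolan-3-yl]methyl-trimethylazanium iodide | C[N+](C)(C)CC1C(=O)O[C@H](CCCCCCCCCCCCCCC(=O)O)[C@H]1C(=O)O.[I-]
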